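Everything rests on cutting the C14–C15 bond of the oxepane (ring C). A tricyclic enone (rings A, B and D) whose quaternary C3 oxygen carries a 2-bromoallyl group is cyclised by palladium-catalysed coupling of its vinylic carbon with the C14 enolate; one operation closes ring C, forms C14–C15 and sets C14. The step exploits two features: C14 is the α′ carbon of the C13 ketone of ring A, and the C3 oxygen lies over the ring A face that bears C2, so C15 can only arrive cis to C2. The precursor comes from a butenolide Diels–Alder adduct; C4 is masked as a PMB ether, which cannot migrate to the C3 alkoxide.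

Key step: step 20

Remark: atoms are numbered as in the target (ring A: C1, C10–C14; ring B: C1, C2, O, C9, C10; ring C: C1–C3, O, C16, C15, C14; ring D: O, C2–C9); the C13 carbinol configuration in 7–24 and the C11 configuration in 5 are drawn as expected but are immaterial because both centres become trigonal again, and 10 and 14 are epimer mixtures (at C9 and C3) that converge.

Step 1
Reactants: 1 (S)-5-(hydroxymethyl)furan-2(5H)-one
Product: 2 (S)-5-[(tert-butyldimethylsilyloxy)methyl]furan-2(5H)-one
Conditions: TBSCl, imidazole, DMF, 0 → 25 °C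
Reagents that add atoms: tert-butyldimethylsilyl chloride, CC(C)(C)[Si](C)(C)Cl
Why: Imidazole-promoted silyl ether formation on the primary alcohol is mild enough to leave the base-sensitive butenolide and its stereocentre, the future C2, untouched.

Step 2
Reactants: 3 (E)-pent-3-en-2-one
Product: 4 (E)-2-(trimethylsilyloxy)penta-1,3-diene
Conditions: LiN(iPr)2, Me3SiCl, THF, −78 °C
Reagents that add atoms: chlorotrimethylsilane, C[Si](C)(C)Cl
Why: Kinetic deprotonation of the enone at its α′ methyl group with O-silylation in the same flask (enol silane formation) gives the cross-conjugated 2-silyloxy diene with the (E)-propenyl unit intact.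

Step 3
Reactants: 2 (S)-5-[(tert-butyldimethylsilyloxy)methyl]furan-2(5H)-one; 4 (E)-2-(trimethylsilyloxy)penta-1,3-diene
Product: 6 cis-fused enone lactone (ring A with C13 ketone and C11=C12 bearing the C11 methyl; γ-lactone C9(=O)–O–C2; CH2OTBS on C2; H1 and H10 cis; H2 trans to H1), via enol silane cycloadduct 5 (not isolated)
Conditions: PhMe, 130 °C (sealed tube); then Pd(OAc)2 (1 equiv), MeCN, 25 °C
Reagents that add atoms: none
Why: In the thermal Diels–Alder reaction the CH2 terminus of the diene bonds to the β-carbon of the butenolide and the diene adds to the face opposite the C2 side chain, which sets C1 and C10 with H1 and H10 cis to each other and trans to H2, and Saegusa–Ito dehydrogenation of the crude enol silane then places the double bond at C11=C12, the only side that offers a β-hydrogen.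

Step 4
Reactants: 6 cis-fused enone lactone
Product: 7 C13 allylic alcohol (hydroxyl cis to the lactone ring)
Conditions: NaBH4, CeCl3·7H2O, MeOH, −78 → −20 °C
Reagents that add atoms: none
Why: Luche reduction delivers hydride 1,2 to the enone carbonyl from the ring A face opposite the fused lactone and is too mild at low temperature to open the lactone.

Step 5
Reactants: 7 C13 allylic alcohol
Product: 8 C13 TBDPS ether
Conditions: TBDPSCl, imidazole, DMF, 25 °C
Reagents that add atoms: tert-butyldiphenylsilyl chloride, CC(C)(C)[Si](Cl)(c1ccccc1)c1ccccc1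
Why: Silyl ether formation on the secondary allylic alcohol gives a TBDPS group that should withstand the hydride, Lewis acid, Grignard and alkoxide steps ahead and is orthogonal to the primary TBS ether.

Step 6
Reactants: 8 C13 TBDPS ether
Product: 10 C9 lactol acetate (both C9 anomers), via aluminium lactolate 9 (not isolated)
Conditions: iBu2AlH, CH2Cl2, −78 °C; then pyridine, DMAP, Ac2O, −78 → 0 °C
Reagents that add atoms: acetic anhydride, CC(=O)OC(C)=O
Why: Partial reduction of the lactone stops at the tetrahedral aluminium lactolate at −78 °C, and acetylating it in the same flask (reductive acetylation) avoids the open hydroxy aldehyde.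

Step 7
Reactants: 10 C9 lactol acetate
Product: 11 C9-methallyl tetrahydrofuran (C8 cis to C3 across the ring oxygen, trans to C11)
Conditions: methallyltrimethylsilane, BF3·OEt2, CH2Cl2, −78 °C
Reagents that add atoms: trimethyl(2-methylallyl)silane, CC(=C)C[Si](C)(C)C
Why: Hosomi–Sakurai C-glycosylation, in which BF3 ionises the acetate to the ring B oxocarbenium ion and the allylsilane attacks C9 on the convex face of the cis-fused bicycle, anti to the C10–C11 bond, so that the C9 and C2 side chains end up cis on the tetrahydrofuran.

Step 8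
Reactants: 11 C9-methallyl tetrahydrofuran
Product: 12 primary alcohol (C3–OH)
Conditions: CSA (cat.), MeOH/CH2Cl2, 0 °C
Reagents that add atoms: none
Why: Acid-catalysed methanolysis removes the primary TBS ether much faster than the bulkier secondary TBDPS ether (selective desilylation).

Step 9
Reactants: 12 primary alcohol
Product: 13 C3 aldehyde
Conditions: DMP, CH2Cl2, 25 °C
Reagents that add atoms: none
Why: Dess–Martin oxidation gives the aldehyde under non-basic conditions, so the α-oxygenated centre C2 is not epimerised.

Step 10
Reactants: 13 C3 aldehyde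
Product: 14 C3 methyl carbinol (both C3 epimers)
Conditions: MeMgBr, THF, −78 °C
Reagents that add atoms: methylmagnesium bromide, C[Mg]Br
Why: Grignard addition to the aldehyde installs the C3 methyl group, and the mixed configuration of the new carbinol is of no consequence because it is oxidised in the next step.

Step 11
Reactants: 14 C3 methyl carbinol
Product: 15 C3 methyl ketone
Conditions: DMP, CH2Cl2, 25 °C
Reagents that add atoms: none
Why: Dess–Martin oxidation of the secondary alcohol gives the methyl ketone without base and so without epimerising C2.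

Step 12
Reactants: 15 C3 methyl ketone
Product: 17 (3S)-1,2-diol (tertiary C3–OH; primary C4–OH), via β-hydroxysilane 16 (not isolated)
Conditions: (iPrO)Me2SiCH2MgCl, THF, −78 → 0 °C; then KF, KHCO3, 30% H2O2, THF/MeOH, 25 °C
Reagents that add atoms: (isopropoxydimethylsilyl)methylmagnesium chloride, CC(C)O[Si](C)(C)C[Mg]Cl; hydrogen peroxide, OO
Why: Chelation-controlled Grignard addition (Cram cyclic model) sets C3, magnesium bridging the ketone oxygen and the ring B oxygen so that the silylmethyl group enters from the side of H2 and away from C1, and Tamao oxidation of the C–Si bond then unveils the primary alcohol without touching the new centre.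

Step 13
Reactants: 17 (3S)-1,2-diol
Product: 18 α-hydroxy aldehyde (C4 aldehyde, free tertiary C3–OH)
Conditions: SO3·pyridine, DMSO, iPr2NEt, CH2Cl2, 0 °C
Reagents that add atoms: none
Why: Parikh–Doering oxidation converts only the primary hydroxyl, since the tertiary one cannot be oxidised, and unlike periodinane or periodate reagents an activated-sulfoxide oxidant cannot cleave the 1,2-diol.

Step 14
Reactants: 18 α-hydroxy aldehyde
Product: 19 (3S,4R)-homoallylic diol (C4 allyl carbinol, 3,4-syn)
Conditions: allyl bromide, In powder, THF/H2O (1:1), 25 °C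
Reagents that add atoms: allyl bromide, C=CCBr
Why: Indium-mediated Barbier allylation in water runs through the five-membered chelate of the free C3 hydroxyl and the aldehyde oxygen, and the allyl group adds from the side of the C3 methyl, away from bulky C2, which sets C4 in the 3,4-syn relationship of the target.

Step 15
Reactants: 19 (3S,4R)-homoallylic diol
Product: 20 C4 PMB ether (C3–OH free)
Conditions: NaH (1.1 equiv), PMBCl, Bu4NI (cat.), THF/DMF, 0 °C
Reagents that add atoms: 4-methoxybenzyl chloride, COc1ccc(CCl)cc1
Why: Williamson ether synthesis is selective because the secondary alkoxide forms and reacts far faster than the hindered tertiary one, and the resulting benzyl-type ether cannot migrate to the C3 oxygen in the later strongly basic step.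

Step 16
Reactants: 20 C4 PMB ether
Product: 21 tricyclic oxonene (rings A, B and D; (Z)-C6=C7; C3–OH; C4–OPMB; C13–OTBDPS)
Conditions: second-generation Grubbs catalyst RuCl2(=CHPh)(PCy3)(H2IMes) (10 mol %), CH2Cl2 (2 mM), 40 °C
Reagents that add atoms: none
Why: Ring-closing metathesis between the monosubstituted and the 1,1-disubstituted alkene, held close by the cis-2,9-disubstituted tetrahydrofuran, closes the nine-membered ring D, in which the new trisubstituted alkene can only be Z, a closure of a type known for cis-2,5-disubstituted tetrahydrofurans.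

Step 17
Reactants: 21 tricyclic oxonene; 22 2,3-dibromoprop-1-ene
Product: 23 C3 O-(2-bromoallyl) ether
Conditions: NaH, Bu4NI (cat.), THF/DMF, 0 → 25 °C
Reagents that add atoms: none
Why: Williamson etherification in which the sodium alkoxide of the tertiary C3 alcohol displaces the allylic bromide of 22 (SN2) while the vinylic bromide stays inert, no other acidic or migrating group being present because C13 and C4 are blocked as silyl and benzyl-type ethers.

Step 18
Reactants: 23 C3 O-(2-bromoallyl) ether
Product: 24 C13 allylic alcohol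
Conditions: Bu4NF, AcOH, THF, 25 °C
Reagents that add atoms: none
Why: Fluoride cleaves the Si–O bond (desilylation), and the acetic acid buffer keeps the medium from becoming basic enough to dehydrobrominate the 2-bromoallyl ether.

Step 19
Reactants: 24 C13 allylic alcohol
Product: 25 tricyclic enone, precursor of the key step (C14 unsubstituted; C3–OCH2C(Br)=CH2; C4–OPMB)
Conditions: DMP, CH2Cl2, 25 °C
Reagents that add atoms: none
Why: Dess–Martin oxidation of the allylic alcohol restores the ring A enone and removes the temporary C13 centre, leaving the alkenyl bromide and the PMB ether untouched.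

Step 20
Reactants: 25 tricyclic enone
Product: 26 tetracyclic enone with exocyclic C15 methylene (ring C closed; H14 cis to H1; C4–OPMB)
Conditions: Pd(PPh3)4 (20 mol %), KOPh, THF, 65 °C
Reagents that add atoms: none
Why: Zerovalent palladium inserts into the C15–Br bond to give an alkenylpalladium bromide (divalent palladium), phenoxide forms the ketone enolates reversibly, the C14 enolate replaces bromide on the metal, and reductive elimination from the eight-membered oxapalladacycle forms C14–C15 and returns zerovalent palladium. The closest known reaction type is the palladium-catalysed intramolecular α-alkenylation of ketone enolates with vinyl halides. Ring C closes as a seven-membered ring in an enol-exo sense, the enolate C13=C14 bond staying outside the new ring and the alkene staying exocyclic on C15. C14, the only new stereocentre, is set by the tether: the C3 oxygen hangs over the ring A face that carries C2, so C15 is delivered cis to C2, and the same cis fusion of rings A and C is expected if C14 equilibrates through its enolate. The step needs regioselection among the enolisable sites and survival of the exocyclic alkene; only the C14 enolate can reach the metal in an unstrained ring, whereas the γ sites (C10 and the C11 methyl) cannot, and the weak base KOPh with its conjugate acid phenol returns any product enolate to the ketone by protonation at C14 and so keeps the alkene out of conjugation.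

Step 21
Reactants: 26 tetracyclic enone with exocyclic C15 methylene
Product: 27 (15R)-15-methyl tetracycle (C4–OPMB)
Conditions: RhCl(PPh3)3 (10 mol %), H2 (1 atm), PhH, 25 °C
Reagents that add atoms: none
Why: Homogeneous hydrogenation with RhCl(PPh3)3 reduces only the 1,1-disubstituted exocyclic alkene, and hydrogen should add to its outer face, the one flanked by the flat C13 carbonyl, because the inner face is covered by C4 of ring D and by H1, which puts H15 cis to C13 as in the target.

Step 22
Reactants: 27 (15R)-15-methyl tetracycle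
Product: 28 C4 alcohol
Conditions: DDQ, CH2Cl2/pH 7 buffer, 0 °C
Reagents that add atoms: none
Why: Oxidative cleavage of the 4-methoxybenzyl ether by DDQ (hydride abstraction to the oxocarbenium ion, then hydrolysis) spares the enone, the ring D alkene and both ring ethers.

Step 23
Reactants: 28 C4 alcohol
Product: 29 target butanoate (CNP0271677.1)
Conditions: (PrCO)2O, Et3N, DMAP, CH2Cl2, 25 °C
Reagents that add atoms: butanoic anhydride, CCCC(=O)OC(=O)CCC
Why: DMAP-catalysed acylation of the secondary C4 alcohol with the anhydride (Steglich-type esterification) gives the butanoate.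

Compound list
1 | (S)-5-(hydroxymethyl)furan-2(5H)-one | O=C1C=C[C@@H](CO)O1 | starting material
2 | (S)-5-[(tert-butyldimethylsilyloxy)methyl]furan-2(5H)-one | O=C1C=C[C@@H](CO[Si](C)(C)C(C)(C)C)O1 | intermediate
3 | (E)-pent-3-en-2-one | C/C=C/C(C)=O | starting material
4 | (E)-2-(trimethylsilyloxy)penta-1,3-diene | C/C=C/C(=C)O[Si](C)(C)C | intermediate
5 | enol silane cycloadduct (cis-fused lactone; C13–OSiMe3 on C12=C13; C11 methyl cis to C9) | CC(C)(C)[Si](C)(C)OC[C@H]1OC(=O)[C@H]2[C@@H]1CC(O[Si](C)(C)C)=C[C@H]2C | intermediate
6 | cis-fused enone lactone (C13 ketone, C11=C12, C11 methyl; lactone C9(=O)–O–C2; CH2OTBS on C2) | CC(C)(C)[Si](C)(C)OC[C@H]1OC(=O)[C@H]2[C@@H]1CC(=O)C=C2C | intermediate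
7 | C13 allylic alcohol (OH cis to the lactone ring) | CC(C)(C)[Si](C)(C)OC[C@H]1OC(=O)[C@H]2[C@@H]1C[C@@H](O)C=C2C | intermediate
8 | C13 TBDPS ether | CC(C)(C)[Si](C)(C)OC[C@H]1OC(=O)[C@H]2[C@@H]1C[C@@H](O[Si](c3ccccc3)(c3ccccc3)C(C)(C)C)C=C2C | intermediate
9 | diisobutylaluminium lactolate of 8 | CC(C)(C)[Si](C)(C)OC[C@H]1OC(O[Al](CC(C)C)CC(C)C)[C@H]2[C@@H]1C[C@@H](O[Si](c3ccccc3)(c3ccccc3)C(C)(C)C)C=C2C | intermediate
10 | C9 lactol acetate (both C9 anomers) | CC(C)(C)[Si](C)(C)OC[C@H]1OC(OC(C)=O)[C@H]2[C@@H]1C[C@@H](O[Si](c3ccccc3)(c3ccccc3)C(C)(C)C)C=C2C | intermediate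
11 | C9-methallyl tetrahydrofuran (C8 cis to C3 across the ring oxygen) | CC(C)(C)[Si](C)(C)OC[C@H]1O[C@@H](CC(C)=C)[C@H]2[C@@H]1C[C@@H](O[Si](c3ccccc3)(c3ccccc3)C(C)(C)C)C=C2C | intermediate
12 | primary alcohol (C3–OH) | OC[C@H]1O[C@@H](CC(C)=C)[C@H]2[C@@H]1C[C@@H](O[Si](c3ccccc3)(c3ccccc3)C(C)(C)C)C=C2C | intermediate
13 | C3 aldehyde | O=C[C@H]1O[C@@H](CC(C)=C)[C@H]2[C@@H]1C[C@@H](O[Si](c3ccccc3)(c3ccccc3)C(C)(C)C)C=C2C | intermediate
14 | C3 methyl carbinol (both C3 epimers) | CC(O)[C@H]1O[C@@H](CC(C)=C)[C@H]2[C@@H]1C[C@@H](O[Si](c3ccccc3)(c3ccccc3)C(C)(C)C)C=C2C | intermediate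
15 | C3 methyl ketone | CC(=O)[C@H]1O[C@@H](CC(C)=C)[C@H]2[C@@H]1C[C@@H](O[Si](c3ccccc3)(c3ccccc3)C(C)(C)C)C=C2C | intermediate
16 | β-hydroxysilane ((3R)-carbinol; C4 as CH2SiMe2(OiPr)) | CC(C)O[Si](C)(C)C[C@](C)(O)[C@H]1O[C@@H](CC(C)=C)[C@H]2[C@@H]1C[C@@H](O[Si](c3ccccc3)(c3ccccc3)C(C)(C)C)C=C2C | intermediate
17 | (3S)-1,2-diol (tertiary C3–OH, primary C4–OH) | OC[C@](C)(O)[C@H]1O[C@@H](CC(C)=C)[C@H]2[C@@H]1C[C@@H](O[Si](c3ccccc3)(c3ccccc3)C(C)(C)C)C=C2C | intermediate
18 | α-hydroxy aldehyde (C4 aldehyde) | O=C[C@](C)(O)[C@H]1O[C@@H](CC(C)=C)[C@H]2[C@@H]1C[C@@H](O[Si](c3ccccc3)(c3ccccc3)C(C)(C)C)C=C2C | intermediate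
19 | (3S,4R)-homoallylic diol (3,4-syn) | C=CC[C@@H](O)[C@](C)(O)[C@H]1O[C@@H](CC(C)=C)[C@H]2[C@@H]1C[C@@H](O[Si](c3ccccc3)(c3ccccc3)C(C)(C)C)C=C2C | intermediate
20 | C4 PMB ether of 19 (C3–OH free) | C=CC[C@@H](OCc1ccc(OC)cc1)[C@](C)(O)[C@H]1O[C@@H](CC(C)=C)[C@H]2[C@@H]1C[C@@H](O[Si](c3ccccc3)(c3ccccc3)C(C)(C)C)C=C2C | intermediate
21 | tricyclic oxonene (rings A, B, D; (Z)-C6=C7; C3–OH; C4–OPMB; C13–OTBDPS) | COc1ccc(cc1)CO[C@@H]1C/C=C(/C)C[C@@H]2O[C@@H]([C@@H]3[C@H]2C(C)=C[C@H](O[Si](c4ccccc4)(c4ccccc4)C(C)(C)C)C3)[C@@]1(C)O | intermediate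
22 | 2,3-dibromoprop-1-ene | C=C(Br)CBr | starting material
23 | C3 O-(2-bromoallyl) ether of 21 | COc1ccc(cc1)CO[C@@H]1C/C=C(/C)C[C@@H]2O[C@@H]([C@@H]3[C@H]2C(C)=C[C@H](O[Si](c4ccccc4)(c4ccccc4)C(C)(C)C)C3)[C@@]1(C)OCC(Br)=C | intermediate
24 | C13 allylic alcohol (desilylated 23) | COc1ccc(cc1)CO[C@@H]1C/C=C(/C)C[C@@H]2O[C@@H]([C@@H]3[C@H]2C(C)=C[C@H](O)C3)[C@@]1(C)OCC(Br)=C | intermediate
25 | tricyclic enone, key-step precursor (C14 unsubstituted; C3 O-(2-bromoallyl); C4–OPMB) | COc1ccc(cc1)CO[C@@H]1C/C=C(/C)C[C@@H]2O[C@@H]([C@@H]3[C@H]2C(C)=CC(=O)C3)[C@@]1(C)OCC(Br)=C | intermediate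
26 | tetracyclic enone with exocyclic C15 methylene (C4–OPMB) | COc1ccc(cc1)CO[C@@H]1C/C=C(/C)C[C@@H]2O[C@H]3[C@@H]4[C@H]2C(C)=CC(=O)[C@@H]4C(=C)CO[C@@]13C | intermediate
27 | (15R)-15-methyl tetracycle (C4–OPMB) | COc1ccc(cc1)CO[C@@H]1C/C=C(/C)C[C@@H]2O[C@H]3[C@@H]4[C@H]2C(C)=CC(=O)[C@@H]4[C@@H](C)CO[C@@]13C | intermediate
28 | C4 alcohol | O[C@@H]1C/C=C(/C)C[C@@H]2O[C@H]3[C@@H]4[C@H]2C(C)=CC(=O)[C@@H]4[C@@H](C)CO[C@@]13C | intermediate
29 | CNP0271677.1, (1R,2S,3S,4R,9S,10S,14R,15R,6Z)-C4 butanoate | CCCC(=O)O[C@@H]1C/C=C(/C)C[C@@H]2O[C@H]3[C@@H]4[C@H]2C(C)=CC(=O)[C@@H]4[C@@H](C)CO[C@@]13C | target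

Total steps: 23. Longest linear sequence: 22 steps (1 to 29 by steps 1 and 3–23; step 2 makes the diene).

Steps most likely to fail

Step 20 (key step). What may go wrong: enolisation at the γ positions with loss of configuration at C10, base-driven migration of the exocyclic alkene into conjugation with the ketone, or loss of bromine by protonation when the seven-membered closure is slow. The fallback sets out from 25 and returns at 26; it fixes the regiochemistry of the enolate before the metal is present. LiN(SiMe3)2 with Me3SiCl in THF at −78 °C should deprotonate the enone kinetically at C14 and give the cross-conjugated C13 trimethylsilyl dienol ether F1. Heating this with Bu3SnF and catalytic Pd(PPh3)4 in benzene turns the enol silane into a tin enolate, which couples with the alkenyl bromide without any Brønsted base (the known fluoride-promoted coupling of enol silanes with organic bromides).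

Step 21. What may go wrong: delivery of hydrogen to both faces of the methylene, or isomerisation of the alkene into the ring before it is reduced. The fallback sets out from 26 and returns at 27; it replaces steric approach control by substrate direction. With [Ir(cod)(PCy3)(py)]PF6 (low loading) in CH2Cl2 under H2, the cationic iridium binds the C13 carbonyl oxygen and should pass hydrogen to the alkene face on which C13 lies (carbonyl-directed hydrogenation). The reaction is stopped before the hindered C6=C7 alkene reacts; no new compound is isolated on this path.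

Step 17. What may go wrong: sluggish alkylation of the hindered tertiary alkoxide while the base strips HBr from 22. The fallback sets out from 21 and returns at 23; it builds the ether in two stages from a smaller electrophile that cannot eliminate. NaH and propargyl bromide in THF/DMF should give the C3 propargyl ether F2. Hydrostannation with Bu3SnH and catalytic Mo(CO)3(CNtBu)3, which places tin on the internal carbon of propargylic ethers, gives the C3 2-(tributylstannyl)allyl ether F3. N-Bromosuccinimide in CH2Cl2 at −78 °C then exchanges tin for bromine and gives 23.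

Further compounds
F1 | step 20 | C13 trimethylsilyl dienol ether of 25 (C13=C14) | COc1ccc(cc1)CO[C@@H]1C/C=C(/C)C[C@@H]2O[C@@H]([C@@H]3[C@H]2C(C)=CC(O[Si](C)(C)C)=C3)[C@@]1(C)OCC(Br)=C
F0 | step 21 | none | none
F2 | step 17 | C3 propargyl ether of 21 | COc1ccc(cc1)CO[C@@H]1C/C=C(/C)C[C@@H]2O[C@@H]([C@@H]3[C@H]2C(C)=C[C@H](O[Si](c4ccccc4)(c4ccccc4)C(C)(C)C)C3)[C@@]1(C)OCC#C
F3 | step 17 | C3 2-(tributylstannyl)allyl ether of 21 | COc1ccc(cc1)CO[C@@H]1C/C=C(/C)C[C@@H]2O[C@@H]([C@@H]3[C@H]2C(C)=C[C@H](O[Si](c4ccccc4)(c4ccccc4)C(C)(C)C)C3)[C@@]1(C)OCC(=C)[Sn](CCCC)(CCCC)CCCC
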